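## Analysis of the target

The target 18 is a depside: one aryl ester joins two benzene rings, and there is no stereocentre, so the problem is one of chemo- and regiocontrol only. Ring A is the acyl half, a benzoyl group with OH at C2, OMe at C4 and a 2-oxopentyl chain at C6. Ring B is 2,4-dihydroxy-6-propylbenzoic acid, acylated at O4 and carrying a free carboxyl at C1 between an OH and the propyl group. The ester carbonyl sits between two ortho substituents of ring A, so it is the most hindered place to form a bond, yet the finished aryl ester is an activated one that gives up its acyl group easily. The side-chain ketone is the dangerous neighbour: its enol oxygen lies five atoms from the ester carbon, and acid or base can close it to a 3-propylisocoumarin with expulsion of ring B. The ring B acid is a β-resorcylic acid that decarboxylates in acid or on heating, so it must be released last and under neutral conditions. Three phenolic OH groups are present, and the single O-methyl group must sit on ring A O4 alone. The feature that the route exploits is that ring A, with its ester carbon, C1 to C6, oxygen on C2 and C4 and a carbon chain on C6, maps atom for atom onto a folded 3,5,7-trioxoalkanoate ester. Ring A can therefore be built on the ester oxygen of ring B instead of being attached to it as a finished, hindered acid.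

## Retrosynthetic reasoning

18 to 17. The carboxyl of ring B is released last from its benzyl ester 17 by hydrogenolysis. This is the only neutral unmasking that leaves the depside ester, the ketone and the acid-sensitive β-resorcylic acid untouched.

17 to 16. The side-chain ketone is traced back to the dioxolane in 16. The mask is needed from the start: it keeps this fourth carbonyl out of every enolisation and cyclisation, and it blocks isocoumarin formation while bases are in use.

16 to 15. The O-methyl bond at ring A O4 is cut. In 15 this is the only phenol that is not locked in a hydrogen bond to an ortho carbonyl, so a reaction that discriminates on acidity and accessibility can place the methyl group without protecting groups.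

15 to 8 and 11 (key disconnection). Two bonds are cut at once: the depside C(=O)–O bond and the ring A C1–C6 bond. Ring A then unfolds through aldol adduct 14 to the open 3,5,7-trioxo ester 13, which is the adduct of phenol 11 and acylketene 12. The ketene in turn is the cycloreversion product of dioxinone 8. The cut is placed here because the ester carbon is unhindered as long as ring A does not exist, and because one operation then delivers both the hardest bond and the whole arene. The forward reaction must capture 12 with O4 of 11 and then close C2 onto C7 without ejecting the aryl oxide.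

8 to 6 and 3. The chain of 8 is cut between C4' (the outer ketone carbon) and C3' (the methylene towards the ring). This gives the dianion 7 of keto-dioxinone 6 as nucleophile and Weinreb amide 3 as acyl donor. Both halves are small, and the cut places the ketal two carbons away from the new bond.

3 to 2 to 1, 6 to 5 to 4, 11 to 10 to 9. The amide 3 comes from ketal ester 2 and this from β-keto ester 1. The keto-dioxinone 6 comes from the dienolate 5 of dioxinone 4 by C-acetylation. The phenol 11 comes from acid 10 by O-benzylation of the carboxylate, and 10 from the resorcinol 9 by ortho-carboxylation. All three starting materials (1, 4, 9) are commercial.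

## Alternatives that were turned down

Alternative 1: the textbook disconnection cuts only the depside C(=O)–O bond and keeps both rings intact. The forward key step is acylation of O4 of 11 by the activated ring A acid 2-(benzyloxy)-4-methoxy-6-[(2-propyl-1,3-dioxolan-2-yl)methyl]benzoic acid (A1), by carbodiimide or mixed-anhydride activation, followed by ketal hydrolysis and hydrogenolysis. It was turned down for three reasons.
- The acyl carbon of A1 lies between two ortho substituents, so a weakly nucleophilic phenol must attack at the most hindered carbonyl available, under activation that the dioxolane has to survive.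
- A1 itself needs lateral metalation and acylation of an O-protected orsellinate ester, ketalisation, differentiation of the two ring oxygens and saponification of a di-ortho-substituted ester. That is at least six steps, more than the whole dioxinone branch of the chosen route.
- Without its protecting groups the acid collapses to the isocoumarin A2, so no step can be saved by leaving them off.

Alternative 2: the same ester bond is cut, but ring A is delivered as the enol lactone 8-hydroxy-6-methoxy-3-propyl-1H-isochromen-1-one (A2). Its lactone carbonyl is the depside carbonyl and its C3–C4 enol is the latent 2-oxopentyl ketone. The forward key step is ring-opening acyl transfer from A2 to the phenoxide of 11, which would create ester and ketone together with perfect atom economy. It was turned down on mechanistic grounds.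
- The equilibrium is expected to run backwards: the opened product holds an enol(ate) oxygen five atoms from an activated aryl ester, and re-closure regenerates a conjugated lactone and a stabilised phenoxide with a gain in entropy.
- Every base that activates the phenol also catalyses this return.
- The same base opens a C-acylation path to a naphthalene-1,3-diol.

Alternative 3: ring A is cut across C1–C2 and C5–C6 in a [4+2] sense. The forward key step is a Diels–Alder reaction of 1,3-dimethoxy-1-(trimethylsilyloxy)buta-1,3-diene (A4) with the aryl ynoate benzyl 2-hydroxy-6-propyl-4-{[4-(2-propyl-1,3-dioxolan-2-yl)but-2-ynoyl]oxy}benzoate (A3), followed by aromatisation with loss of one methoxy group. The polarity of A4 would give the 2-OH/4-OMe/6-alkyl pattern directly, with no selective methylation. It was turned down for three reasons.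
- A γ-alkyl ynoate is a poor dienophile and would need temperatures at which the silyl ketene acetal A4 degrades.
- The propargylic CH2 of A3, between alkyne and ketal, invites isomerisation to an allenoate, and aryl ynoates also take up phenols by conjugate addition.
- The parent ynoic acid costs about four steps, and the ester bond is still made by a conventional acylation, so the cycloaddition buys only the ring, at higher risk than the aldol closure.

Key step: step 7

## Route

Step 1
Reactants: 1 ethyl 3-oxohexanoate
Product: 2 ethyl 2-(2-propyl-1,3-dioxolan-2-yl)acetate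
Conditions: HOCH2CH2OH (1.5 equiv), pTsOH·H2O (cat.), PhMe, reflux, Dean–Stark trap
Reagents that add atoms: ethylene glycol (ethane-1,2-diol), OCCO
Why: Acid-catalysed ketalisation of the ketone of a β-keto ester with azeotropic removal of water; the ester is untouched, and the dioxolane masks the future side-chain carbonyl against enolisation and aldol chemistry in all later steps.

Step 2
Reactants: 2 ethyl 2-(2-propyl-1,3-dioxolan-2-yl)acetate
Product: 3 N-methoxy-N-methyl-2-(2-propyl-1,3-dioxolan-2-yl)acetamide
Conditions: MeNH(OMe)·HCl (1.5 equiv), iPrMgCl (3.0 equiv), THF, −20 to 0 °C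
Reagents that add atoms: N,O-dimethylhydroxylamine hydrochloride, CNOC.Cl
Why: Direct aminolysis of the ester by the magnesium amide formed in the flask (Weinreb amide synthesis); the amide nucleophile reacts faster than the ester is enolised, and the ketal is inert to the Grignard base at this temperature.

Step 3
Reactants: 4 2,2,6-trimethyl-4H-1,3-dioxin-4-one
Product: 6 2,2-dimethyl-6-(2-oxopropyl)-4H-1,3-dioxin-4-one, via lithium dienolate 5 (not isolated)
Conditions: 4 (2.0 equiv), LiN(SiMe3)2 (2.0 equiv), THF, −78 °C; then AcCl (1.0 equiv), −78 °C; aq. NH4Cl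
Reagents that add atoms: acetyl chloride, CC(Cl)=O
Why: Vinylogous Claisen acylation: dienolate 5 is acylated at its γ-carbon by the acid chloride. The second equivalent of 5 takes up the more acidic product, so the reaction should stop at the mono-ketone.

Step 4
Reactants: 6 2,2-dimethyl-6-(2-oxopropyl)-4H-1,3-dioxin-4-one; 3 N-methoxy-N-methyl-2-(2-propyl-1,3-dioxolan-2-yl)acetamide
Product: 8 2,2-dimethyl-6-[2,4-dioxo-5-(2-propyl-1,3-dioxolan-2-yl)pentyl]-4H-1,3-dioxin-4-one, via dilithium dianion 7 (not isolated)
Conditions: 6, LiN(iPr)2 (2.2 equiv), THF, −78 °C; then 3 (0.9 equiv), −78 to −30 °C; aq. NH4Cl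
Reagents that add atoms: none
Why: Claisen-type acylation of a 1,3-dicarbonyl dianion: 7 reacts at its terminal, most basic carbon. The N-methoxy-N-methyl amide releases the new ketone only at work-up, so the acidic triketide product never meets the dianion and over-addition is avoided.

Step 5
Reactants: 9 5-propylbenzene-1,3-diol
Product: 10 2,4-dihydroxy-6-propylbenzoic acid
Conditions: MeOMgOCO2Me (2 M in DMF, 4 equiv), 120 °C; then cold 2 M aq. HCl
Reagents that add atoms: methoxymagnesium methyl carbonate, COC(=O)O[Mg]OC
Why: Chelation-driven ortho-carboxylation of a phenol (Kolbe–Schmitt-type reaction with methyl magnesium carbonate); the magnesium salicylate chelate drives the equilibrium. Carboxylation at the ring carbon between OH and the alkyl group is the expected outcome for 5-alkylresorcinols.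

Step 6
Reactants: 10 2,4-dihydroxy-6-propylbenzoic acid
Product: 11 benzyl 2,4-dihydroxy-6-propylbenzoate
Conditions: BnBr (1.05 equiv), KHCO3 (1.2 equiv), DMF, 23 °C
Reagents that add atoms: benzyl bromide, BrCc1ccccc1
Why: SN2 alkylation of the carboxylate; KHCO3 deprotonates only the carboxylic acid, so the phenols should stay free, and no heat or acid is applied that could decarboxylate 10.

Step 7
Reactants: 8 2,2-dimethyl-6-[2,4-dioxo-5-(2-propyl-1,3-dioxolan-2-yl)pentyl]-4H-1,3-dioxin-4-one; 11 benzyl 2,4-dihydroxy-6-propylbenzoate
Product: 15 benzyl 4-({2,4-dihydroxy-6-[(2-propyl-1,3-dioxolan-2-yl)methyl]benzoyl}oxy)-2-hydroxy-6-propylbenzoate, via acylketene 12 (not isolated), via triketo aryl ester 13 (not isolated), via aldol adduct 14 (not isolated)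
Conditions: 11 (2.0 equiv), PhMe (0.2 M), 110 °C, 1 h; cool to 23 °C; Et3N (2 equiv), CH2Cl2, 23 °C; then AcOH
Reagents that add atoms: none
Why: Heating 8 triggers a retro-hetero-Diels–Alder cycloreversion that expels acetone and gives acylketene 12, whose sp carbonyl carbon is unhindered, so the depside C(=O)–O bond forms before the two ortho substituents that would shield it exist; the non-chelated, more nucleophilic 4-OH of 11 adds across the ketene while its 2-OH stays locked in a hydrogen bond to the benzyl ester. The resulting 3,5,7-trioxo ester 13 is enolised by Et3N, and its C2 carbon (between ester and ketone) adds to the C7 ketone in a 6-(enolendo)-exo-trig aldol closure to 14, the only six-membered carbocyclisation open to the acidic methylenes that keeps the aryl oxide; E1cB loss of water and enolisation then give the aromatic ring A of 15. The closest known reaction type is the thermolysis of 6-(2,4-dioxoalkyl)dioxinones in the presence of alcohols followed by base-mediated aldol aromatisation to resorcylate esters, together with the known capture of dioxinone-derived acylketenes by phenols to give aryl β-keto esters. No stereocentre has to be controlled: the two stereocentres of 14 are erased on aromatisation. The step needs three selectivities: intermolecular capture of 12 ahead of its own lactonisation to a 4-hydroxypyran-2-one (secured by excess 11 at high concentration), aldol closure ahead of Claisen closure or lactonisation that would eject the aryl oxide (secured by the mild amine base and the higher electrophilicity of the ketone), and exclusion of the fourth carbonyl from any cyclisation (secured by the dioxolane, which leaves C8 only weakly acidic and C9 non-electrophilic). The benzyl ester and the ketal should both be inert at 110 °C under these neutral to weakly basic conditions.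

Step 8
Reactants: 15 benzyl 4-({2,4-dihydroxy-6-[(2-propyl-1,3-dioxolan-2-yl)methyl]benzoyl}oxy)-2-hydroxy-6-propylbenzoate
Product: 16 benzyl 2-hydroxy-4-({2-hydroxy-4-methoxy-6-[(2-propyl-1,3-dioxolan-2-yl)methyl]benzoyl}oxy)-6-propylbenzoate
Conditions: MeOH (1.2 equiv), PPh3 (1.2 equiv), iPrO2CN=NCO2iPr (1.2 equiv), THF, 0 to 23 °C
Reagents that add atoms: methanol, CO
Why: Mitsunobu etherification: only the ring A 4-OH is free of a hydrogen bond to an ortho carbonyl and acidic enough to protonate the betaine, so it should be methylated selectively. The conditions are neutral, which protects the depside ester.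

Step 9
Reactants: 16 benzyl 2-hydroxy-4-({2-hydroxy-4-methoxy-6-[(2-propyl-1,3-dioxolan-2-yl)methyl]benzoyl}oxy)-6-propylbenzoate
Product: 17 benzyl 2-hydroxy-4-{[2-hydroxy-4-methoxy-6-(2-oxopentyl)benzoyl]oxy}-6-propylbenzoate
Conditions: 1 M aq. HCl/THF (1:4), 23 °C
Reagents that add atoms: water, O
Why: Acid-catalysed hydrolysis of the dioxolane through the oxocarbenium ion; with water in excess at 23 °C, ketal cleavage should be much faster than enolisation of the new ketone, which is what isocoumarin formation requires. The benzyl ester still protects the acid against decarboxylation.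

Step 10
Reactants: 17 benzyl 2-hydroxy-4-{[2-hydroxy-4-methoxy-6-(2-oxopentyl)benzoyl]oxy}-6-propylbenzoate
Product: 18 2-hydroxy-4-{[2-hydroxy-4-methoxy-6-(2-oxopentyl)benzoyl]oxy}-6-propylbenzoic acid (CNP0187582.0)
Conditions: H2 (1 atm), Pd/C (palladium metal on carbon, 10 wt%), EtOAc, 23 °C
Reagents that add atoms: none
Why: Catalytic hydrogenolysis of the benzyl ester under neutral conditions; the dialkyl ketone, the aryl ester and the aryl methyl ether are not reduced at 1 atm, and the free acid is never exposed to acid or heat.

## Compound list

1 | ethyl 3-oxohexanoate | CCCC(=O)CC(=O)OCC | starting material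
2 | ethyl 2-(2-propyl-1,3-dioxolan-2-yl)acetate | CCCC1(CC(=O)OCC)OCCO1 | intermediate
3 | N-methoxy-N-methyl-2-(2-propyl-1,3-dioxolan-2-yl)acetamide | CCCC1(CC(=O)N(C)OC)OCCO1 | intermediate
4 | 2,2,6-trimethyl-4H-1,3-dioxin-4-one | CC1=CC(=O)OC(C)(C)O1 | starting material
5 | lithium dienolate of 4 (lithium 2,2-dimethyl-6-methylidene-6H-1,3-dioxin-4-olate), not isolated | [Li+].C=C1C=C([O-])OC(C)(C)O1 | intermediate
6 | 2,2-dimethyl-6-(2-oxopropyl)-4H-1,3-dioxin-4-one | CC(=O)CC1=CC(=O)OC(C)(C)O1 | intermediate
7 | dilithium dianion of 6 (dilithium 2,2-dimethyl-6-(2-oxidoprop-2-en-1-ylidene)-6H-1,3-dioxin-4-olate), not isolated | [Li+].[Li+].C=C([O-])C=C1C=C([O-])OC(C)(C)O1 | intermediate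
8 | 2,2-dimethyl-6-[2,4-dioxo-5-(2-propyl-1,3-dioxolan-2-yl)pentyl]-4H-1,3-dioxin-4-one | CCCC1(CC(=O)CC(=O)CC2=CC(=O)OC(C)(C)O2)OCCO1 | intermediate
9 | 5-propylbenzene-1,3-diol | CCCc1cc(O)cc(O)c1 | starting material
10 | 2,4-dihydroxy-6-propylbenzoic acid | CCCc1cc(O)cc(O)c1C(=O)O | intermediate
11 | benzyl 2,4-dihydroxy-6-propylbenzoate | CCCc1cc(O)cc(O)c1C(=O)OCc1ccccc1 | intermediate
12 | acylketene 8-(2-propyl-1,3-dioxolan-2-yl)oct-1-ene-1,3,5,7-tetrone, not isolated | CCCC1(CC(=O)CC(=O)CC(=O)C=C=O)OCCO1 | intermediate
13 | benzyl 2-hydroxy-6-propyl-4-{[3,5,7-trioxo-8-(2-propyl-1,3-dioxolan-2-yl)octanoyl]oxy}benzoate, not isolated | CCCC1(CC(=O)CC(=O)CC(=O)CC(=O)Oc2cc(O)c(C(=O)OCc3ccccc3)c(CCC)c2)OCCO1 | intermediate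
14 | benzyl 2-hydroxy-4-[({2-hydroxy-4,6-dioxo-2-[(2-propyl-1,3-dioxolan-2-yl)methyl]cyclohexyl}carbonyl)oxy]-6-propylbenzoate (mixture of stereoisomers, both stereocentres lost on aromatisation), not isolated | CCCC1(CC2(O)CC(=O)CC(=O)C2C(=O)Oc2cc(O)c(C(=O)OCc3ccccc3)c(CCC)c2)OCCO1 | intermediate
15 | benzyl 4-({2,4-dihydroxy-6-[(2-propyl-1,3-dioxolan-2-yl)methyl]benzoyl}oxy)-2-hydroxy-6-propylbenzoate | CCCC1(Cc2cc(O)cc(O)c2C(=O)Oc2cc(O)c(C(=O)OCc3ccccc3)c(CCC)c2)OCCO1 | intermediate
16 | benzyl 2-hydroxy-4-({2-hydroxy-4-methoxy-6-[(2-propyl-1,3-dioxolan-2-yl)methyl]benzoyl}oxy)-6-propylbenzoate | CCCC1(Cc2cc(OC)cc(O)c2C(=O)Oc2cc(O)c(C(=O)OCc3ccccc3)c(CCC)c2)OCCO1 | intermediate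
17 | benzyl 2-hydroxy-4-{[2-hydroxy-4-methoxy-6-(2-oxopentyl)benzoyl]oxy}-6-propylbenzoate | CCCC(=O)Cc1cc(OC)cc(O)c1C(=O)Oc1cc(O)c(C(=O)OCc2ccccc2)c(CCC)c1 | intermediate
18 | 2-hydroxy-4-{[2-hydroxy-4-methoxy-6-(2-oxopentyl)benzoyl]oxy}-6-propylbenzoic acid (CNP0187582.0) | CCCC(=O)Cc1cc(OC)cc(O)c1C(=O)Oc1cc(O)c(C(=O)O)c(CCC)c1 | target

## Step count and least certain steps

Total step count: 10. Longest linear sequence: 7 steps (steps 1, 2, 4, 7, 8, 9, 10). Steps 3, 5 and 6 are side branches.

Step 7 (key step). Two things are most likely to go wrong.
- The acylketene may be captured by its own enol oxygen (lactonisation to a 4-hydroxypyran-2-one) before the weakly nucleophilic phenol reaches it.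
- After capture, the aryl oxide may be lost from the open chain, by lactonisation or by Claisen closure of C6 onto the ester carbon, because an aryl oxide leaves far more easily than an alkoxide.

Fallback: it sets out from 8 and separates ring formation from ester formation.
- 8 is aromatised alone (Et3N, CH2Cl2, 23 °C) to 7-hydroxy-2,2-dimethyl-5-[(2-propyl-1,3-dioxolan-2-yl)methyl]-4H-1,3-benzodioxin-4-one F1.
- Its single free OH is methylated (MeI, K2CO3, acetone) to 7-methoxy-2,2-dimethyl-5-[(2-propyl-1,3-dioxolan-2-yl)methyl]-4H-1,3-benzodioxin-4-one F2.
- The acetonide is opened (aq. KOH, DMSO, 60 °C, then acidification to pH 4) to 2-hydroxy-4-methoxy-6-[(2-propyl-1,3-dioxolan-2-yl)methyl]benzoic acid F3.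
- F3 is esterified with 11 by carbodiimide activation (N,N'-dicyclohexylcarbodiimide, cat. 4-(dimethylamino)pyridine, CH2Cl2, 23 °C).
- The sequence comes back to the route at 16 and skips 15 and step 8.

Step 4. The dianion may act as a base towards the α-CH2 of 3, or may open the dioxolane by β-elimination, so that acylation stalls and 6 is recovered.

Fallback: it sets out from 2 and 4 and replaces the dianion by soft enolisation followed by decarboxylation.
- 2 is saponified (LiOH, THF/H2O, acidification to pH 4) to 2-(2-propyl-1,3-dioxolan-2-yl)acetic acid F4.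
- F4 is converted under neutral conditions (1-chloro-N,N,2-trimethylprop-1-en-1-amine, CH2Cl2, 0 °C) into 2-(2-propyl-1,3-dioxolan-2-yl)acetyl chloride F5.
- In parallel, 4 is acylated through dienolate 5 with allyl 3-chloro-3-oxopropanoate to allyl 4-(2,2-dimethyl-4-oxo-4H-1,3-dioxin-6-yl)-3-oxobutanoate F6.
- F6 is C-acylated with F5 (MgCl2, pyridine, CH2Cl2, 0 °C) to prop-2-en-1-yl 2-[(2,2-dimethyl-4-oxo-4H-1,3-dioxin-6-yl)acetyl]-3-oxo-4-(2-propyl-1,3-dioxolan-2-yl)butanoate F7.
- Deallylation and decarboxylation with Pd(PPh3)4 (a zerovalent palladium catalyst) and morpholine in THF at 23 °C should bring the sequence back to the route at 8.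

Step 8. Etherification may spill over to one of the chelated hydroxyl groups, or stop short of completion, which leaves mixtures of closely related phenols that are hard to separate.

Fallback: the methyl group is placed before the depside exists. The sequence sets out from 8, follows the path through F1, F2 and F3 described under step 7, where only one hydroxyl is free at the methylation stage, and comes back at 16. It makes no compound of its own (F0).

Step 9. Once the ketone is free, acid may promote attack of its enol oxygen on the depside carbonyl, which closes an isocoumarin and releases the ring B phenol.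

Fallback: the order of the end game is reversed, so that the ketone appears only in the last operation and without aqueous Brønsted acid.
- 16 is hydrogenolysed first (H2, Pd/C, EtOAc) to 2-hydroxy-4-({2-hydroxy-4-methoxy-6-[(2-propyl-1,3-dioxolan-2-yl)methyl]benzoyl}oxy)-6-propylbenzoic acid F8.
- The dioxolane is then transferred to the solvent by Lewis-acid-catalysed exchange (In(OSO2CF3)3 (cat.), acetone, 23 °C).
- The sequence comes back to the route at 18 and skips 17.

## Further compounds

F1 | step 7 | 7-hydroxy-2,2-dimethyl-5-[(2-propyl-1,3-dioxolan-2-yl)methyl]-4H-1,3-benzodioxin-4-one | CCCC1(Cc2cc(O)cc3OC(C)(C)OC(=O)c23)OCCO1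
F2 | step 7 | 7-methoxy-2,2-dimethyl-5-[(2-propyl-1,3-dioxolan-2-yl)methyl]-4H-1,3-benzodioxin-4-one | CCCC1(Cc2cc(OC)cc3OC(C)(C)OC(=O)c23)OCCO1
F3 | step 7 | 2-hydroxy-4-methoxy-6-[(2-propyl-1,3-dioxolan-2-yl)methyl]benzoic acid | CCCC1(Cc2cc(OC)cc(O)c2C(=O)O)OCCO1
F4 | step 4 | 2-(2-propyl-1,3-dioxolan-2-yl)acetic acid | CCCC1(CC(=O)O)OCCO1
F5 | step 4 | 2-(2-propyl-1,3-dioxolan-2-yl)acetyl chloride | CCCC1(CC(=O)Cl)OCCO1
F6 | step 4 | allyl 4-(2,2-dimethyl-4-oxo-4H-1,3-dioxin-6-yl)-3-oxobutanoate | C=CCOC(=O)CC(=O)CC1=CC(=O)OC(C)(C)O1
F7 | step 4 | prop-2-en-1-yl 2-[(2,2-dimethyl-4-oxo-4H-1,3-dioxin-6-yl)acetyl]-3-oxo-4-(2-propyl-1,3-dioxolan-2-yl)butanoate | C=CCOC(=O)C(C(=O)CC1=CC(=O)OC(C)(C)O1)C(=O)CC1(CCC)OCCO1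
F0 | step 8 | none | none
F8 | step 9 | 2-hydroxy-4-({2-hydroxy-4-methoxy-6-[(2-propyl-1,3-dioxolan-2-yl)methyl]benzoyl}oxy)-6-propylbenzoic acid | CCCC1(Cc2cc(OC)cc(O)c2C(=O)Oc2cc(O)c(C(=O)O)c(CCC)c2)OCCO1
A1 | alternative 1 | 2-(benzyloxy)-4-methoxy-6-[(2-propyl-1,3-dioxolan-2-yl)methyl]benzoic acid | CCCC1(Cc2cc(OC)cc(OCc3ccccc3)c2C(=O)O)OCCO1
A2 | alternative 2 | 8-hydroxy-6-methoxy-3-propyl-1H-isochromen-1-one | CCCC1=Cc2cc(OC)cc(O)c2C(=O)O1
A3 | alternative 3 | benzyl 2-hydroxy-6-propyl-4-{[4-(2-propyl-1,3-dioxolan-2-yl)but-2-ynoyl]oxy}benzoate | CCCC1(CC#CC(=O)Oc2cc(O)c(C(=O)OCc3ccccc3)c(CCC)c2)OCCO1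
A4 | alternative 3 | 1,3-dimethoxy-1-(trimethylsilyloxy)buta-1,3-diene (either geometry at C1=C2) | C=C(OC)C=C(OC)O[Si](C)(C)C
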